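## Structural features

The target is a 1-aryl-1,2-dihydronaphthalene. Benzene ring A (C4a, C5, C6, C7, C8, C8a) is fused to a carbocycle (C1 to C4) that carries a 3,4-dihydroxy-2-methoxyphenyl group on C1, 4-hydroxybenzoyl groups on C2 and C3, and a C3=C4 double bond conjugated with ring A and the C3 ketone. The two stereocentres are neighbours and cis: C1 (S) is doubly benzylic, while C2 (S) is α to a ketone and allylic, so it can be lost through an extended enolate. Fragile points are the five free phenols (two catechols, easily oxidised), the dihydronaphthalene (easily dehydrogenated to a naphthalene), the enone (which rules out hydrogenolysis) and the methyl ethers on C8 and C2', which must survive beside oxygens that must be freed. The real difficulty is twofold: a penta-substituted ring A with three neighbouring, differently masked oxygens (C6, C7, C8) and one hydrogen (C5), and a cis C1/C2 pair next to an enolisable carbon. The key step uses the pattern of ring A: C8a, C8, C7, C6 and the C6 oxygen are the five ring atoms of a 2-substituted 3,4-dioxygenated furan and C4a–C5 is a terminal alkyne, so ring A and the carbocycle can be closed together by a furan–alkyne cycloaddition that then aromatises.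

## Logic of the disconnections

**24 to 23.** The four benzyl–oxygen bonds (O3', O4' and the para oxygens of both aroyl groups) are cut. Benzyl ethers survive enolates and 110 °C and can be removed cold without hydrogen. The forward step must leave C3=C4, the C8 and C2' methyl ethers and C2 alone.

**23 to 20.** The O–CH3 bond on C7 is put back. With C7 and C8 both as methyl ethers, the oxygens of ring A come from 6, whose two α-positions are identical, so its attachment at C1 raises no regiochemical question. A furan with two different ether groups would spare this step but would have to be made and could attach at either α-carbon. The forward step must cleave one methyl ether out of four; the free C6 hydroxyl formed in the key step is the handle.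

**20 to 18.** The C2–H bond, and with it the C2 configuration, is disconnected: 20 is the product of face-selective protonation of the C2 enolate of 18. C2 lies between a ketone and the enone and would not keep a configuration through steps 5 to 7. Compounds 10 to 18 can therefore be C2 epimer pairs and no acyclic diastereocontrol is needed. The forward step needs protonation at C2, not C4, from the face away from the C1 aryl group.

**18 to 16 (through 17).** C4a–C8a and C5–C6 are cut and the C8a–O bridge bond is restored. Ring A becomes a furan (C8a, C8, C7, C6, O) and an alkyne (C4a≡C5), and the carbocycle becomes an open chain. Two rings and two C–C bonds are removed without any stereocentre or reagent. The forward step needs the (E) geometry at C3=C4, a terminal enynone that survives heating, and bridge opening at C8a.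

**16 to 15.** The C5–Si bond is cut; the alkyne is carried as its silane through the condensation. The silane must be removed without base strong enough to add to the enynone.

**15 to 10 and 11.** C3=C4 is cut as an aldol condensation between the methylene of one aryl ketone and an ynal. This removes the three-carbon unit 11 and leaves a 1,4-diketone. The forward step needs enolisation at C3 rather than C2, the (E) alkene, and no migration of the double bond toward C2.

**10 to 7 and 8.** C2–C3 is cut. A 1,4-dicarbonyl needs one partner of reversed polarity, here the α-bromo ketone 8. Mono-alkylation is required; the C2 configuration is not.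

**7 to 5 and 6.** C1–C8a is cut as a conjugate Friedel–Crafts addition; C1 is β to the ketone and bonded to a nucleophilic furan α-carbon. This is the only step that sets absolute configuration, and it divides the molecule into two achiral halves. It demands face control at a one-point-binding enone and mono-alkylation of 6.

**5 to 3 and 4.** The C1=C2 double bond of the enone is cut (Claisen–Schmidt); no selectivity problem arises.

**3 to 2 to 1.** The O2' methyl and the O3' and O4' benzyl bonds are cut. The forward steps must tell the 2-hydroxyl, tied to the formyl group, from the other two.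

## Other disconnections considered

**Alternative 1:** The cut is C2–C3, with both ketones hidden in a 2,5-diarylfuran. Substrate A1 carries a finished ring A with a 3-arylpropargyl arm on C4a. The lithium enolate of its C2 ketone (LiN(SiMe3)2) is oxidised at an anode with ferrocene Fe(C5H5)2 as mediator; the α-keto radical closes the carbocycle 6-exo-dig on the alkyne, and after a second oxidation the ketone oxygen traps the vinyl centre to give A2.
- In its favour: the ring A oxygens are differentiated from the start, so no ether has to be cleaved selectively; on this point it is better than the chosen plan. C2 is sp2 until the furan is opened and cannot epimerise early. The mediator potential lies well below that of the alkoxyarenes.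
- Against it: A2 is one oxidation level and one double-bond position away from the target. The furan must be opened oxidatively to the C2=C3 enedione beside six electron-rich arenes and a dihydronaphthalene that aromatises easily. The double bond must then move to C3=C4 with controlled protonation at C2, so the C2 problem returns in a harder form. C1 of A1 bears two ortho-substituted aryl groups of similar size and is harder to set than C1 of 7.
- Comparison: both key steps build two rings and no stereocentre. The cycloaddition of 16 is a reagent-free isomerisation, whereas the anodic cascade needs two electron transfers in the right order. A penta-substituted ring A building block and about four steps after the key step make this route longer.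

**Alternative 2:** The cut is C1–C2 and C3–C4 together. Aldehyde A3 is photoenolised with UV light to an (E)-hydroxy-o-quinodimethane held on Ti(Oi-Pr)4 with a TADDOL ligand, and this adds to the (Z)-enedione A4 to give the all-cis tetralol A5. Loss of the C4 hydroxyl with the C3 hydrogen then gives C3=C4.
- In its favour: it is the most convergent plan. C1 and C2 are formed together and cis through the endo rule and the geometry of A4, so no separate correction of C2 is needed; on stereochemical economy it is better than the chosen plan. The ring A oxygens are differentiated, and the step count should be equal or lower.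
- Against it: the photoenol of A3 comes from a diarylmethane C–H, not a methyl group, so the pendant aryl can point in or out on the diene terminus and only one arrangement gives the wanted C1. Titanium-templated asymmetric induction for such substituted dienols would be an extrapolation. A4 can isomerise to its (E) form under the same light. The β-hydroxy ketone A5 must be dehydrated without epimerising C2.
- Comparison: the chosen plan sets C1 in a separate catalytic step and C2 by substrate control, which is slower but divides the risks. Alternative 2 puts regiochemistry, both stereocentres and the photochemistry into one step.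

**Alternative 3:** The cut is C1–C2. A chiral phosphoric acid dehydrates the racemic diaryl carbinol A6 to a para-quinone methide through its free 4'-hydroxyl, and the enol of the C2 ketone adds to the methide carbon to close the ring and give A7.
- In its favour: it is stereoconvergent from a racemate. Both stereocentres arise in the ring closure under catalyst control and no base is used afterwards, which is better than the chosen plan. Only the debenzylation follows, against three steps here.
- Against it: the 4'-hydroxyl must be free while O3' is benzylated, which needs extra differentiation within one catechol. A plain aryl ketone enol is a weak nucleophile for this chemistry. The carbinol of A6 lies between two ortho-methoxy groups. Its hydroxyl can add to C4 of the neighbouring enone to form a five-membered cyclic ether before any quinone methide forms. Cis versus trans at C2 is not assured.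
- Comparison: both plans close the carbocycle late. The chosen plan needs no catalyst control in the ring closure and builds ring A from a simple furan, where A6 needs a hexasubstituted benzene. Step counts are about equal.

Key step: step 8

**Remarks on the chemistry.**
- Locants C1 to C8a of the target (primes for the pendant aryl ring) are used for all intermediates.
- An open-chain enyne diketone with a single configuration at C2 is not realistic, because C2–H is α to a ketone and allylic to the enynone. Compounds 10 to 18 are therefore planned as C2 epimer pairs (C1 fixed as S, C2 left open in their SMILES) and C2 is set in step 9.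
- Compounds 4 and 8 are taken as purchased benzyl ethers; each is otherwise one or two routine steps from 4'-hydroxyacetophenone.
- The antipode of the ligand in step 4 that gives (S)-7 has to be fixed in a first run; both antipodes are accessible from the two enantiomers of pipecolic acid.

## Route

Step 1
Reactants: 1 2,3,4-trihydroxybenzaldehyde
Product: 2 3,4-bis(benzyloxy)-2-hydroxybenzaldehyde
Conditions: NaH (3.1 equiv), THF–DMF, 0 °C; BnBr (2.05 equiv), 0 °C → rt; aq. HCl
Reagents that add atoms: benzyl bromide, BrCc1ccccc1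
Why: Williamson ether synthesis on the fully deprotonated aldehyde; the oxygen on C2 is conjugated with the formyl group and chelated to sodium with it, so it is the poorest nucleophile and the two benzyl groups should go to O3 and O4.

Step 2
Reactants: 2 3,4-bis(benzyloxy)-2-hydroxybenzaldehyde
Product: 3 3,4-bis(benzyloxy)-2-methoxybenzaldehyde
Conditions: MeI (3 equiv), K2CO3 (2 equiv), DMF, 40 °C
Reagents that add atoms: iodomethane, CI
Why: Williamson O-methylation of the remaining hydrogen-bonded phenol under more forcing conditions; benzyl ethers and the aldehyde are inert.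

Step 3
Reactants: 3 3,4-bis(benzyloxy)-2-methoxybenzaldehyde; 4 1-[4-(benzyloxy)phenyl]ethan-1-one
Product: 5 (E)-1-[4-(benzyloxy)phenyl]-3-[3,4-bis(benzyloxy)-2-methoxyphenyl]prop-2-en-1-one
Conditions: KOH (aq. 40%), EtOH–THF, rt
Reagents that add atoms: none
Why: Claisen–Schmidt aldol condensation; the aldehyde has no α-hydrogen and E1cB loss of water gives the (E)-enone with the aryl group trans to the aroyl group.

Step 4
Reactants: 5 (E)-1-[4-(benzyloxy)phenyl]-3-[3,4-bis(benzyloxy)-2-methoxyphenyl]prop-2-en-1-one; 6 3,4-dimethoxyfuran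
Product: 7 (3S)-1-[4-(benzyloxy)phenyl]-3-[3,4-bis(benzyloxy)-2-methoxyphenyl]-3-(3,4-dimethoxyfuran-2-yl)propan-1-one
Conditions: 6 (3 equiv), Sc(OTf)3 (10 mol %), N,N'-dioxide of 1,3-bis[2-(2,6-diisopropylphenylcarbamoyl)piperidin-1-yl]propane (11 mol %), 4 Å MS, CH2Cl2, 0 °C
Reagents that add atoms: none
Why: Catalytic asymmetric Friedel–Crafts conjugate addition of an electron-rich heteroarene to a chalcone; Sc(OTf)3 in the chiral N,N'-dioxide pocket activates the carbonyl and leaves one face of C1 open to a furan α-carbon (both are equivalent), so C1 (S) is set by the ligand. The excess of 6 should suppress a second alkylation.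

Step 5
Reactants: 7 (3S)-1-[4-(benzyloxy)phenyl]-3-[3,4-bis(benzyloxy)-2-methoxyphenyl]-3-(3,4-dimethoxyfuran-2-yl)propan-1-one; 8 2-bromo-1-[4-(benzyloxy)phenyl]ethan-1-one
Product: 10 1,4-bis[4-(benzyloxy)phenyl]-2-{(S)-[3,4-bis(benzyloxy)-2-methoxyphenyl](3,4-dimethoxyfuran-2-yl)methyl}butane-1,4-dione (C2 epimer pair), via lithium enolate 9 (not isolated)
Conditions: LiN(SiMe3)2 (1.1 equiv), THF, −78 °C; 8 (1.2 equiv), −78 → −20 °C
Reagents that add atoms: none
Why: SN2 alkylation of a lithium ketone enolate by an α-bromo ketone forms C2–C3 and the 1,4-diketone. The C2 configuration is not controlled here and need not be, because step 9 sets it.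

Step 6
Reactants: 10 1,4-bis[4-(benzyloxy)phenyl]-2-{(S)-[3,4-bis(benzyloxy)-2-methoxyphenyl](3,4-dimethoxyfuran-2-yl)methyl}butane-1,4-dione (C2 epimer pair); 11 3-(trimethylsilyl)prop-2-ynal
Product: 15 1,4-bis[4-(benzyloxy)phenyl]-2-{(S)-[3,4-bis(benzyloxy)-2-methoxyphenyl](3,4-dimethoxyfuran-2-yl)methyl}-3-[(E)-3-(trimethylsilyl)prop-2-yn-1-ylidene]butane-1,4-dione (C2 epimer pair), via lithium enolate 12 (not isolated), via lithium aldolate 13 (not isolated), via propargylic mesylate 14 (not isolated)
Conditions: LiN(SiMe3)2 (1.1 equiv), THF, −78 °C; 11 (1.3 equiv); MsCl (1.5 equiv), Et3N (4 equiv), −78 → 20 °C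
Reagents that add atoms: none
Why: Directed aldol addition of the less hindered C3 enolate to the ynal, then mesylation and E1cB elimination. The (E)-enynone (alkyne trans to the aroyl group, cis to C2) is expected because only it lets the aroyl group stay coplanar with C3=C4. A weak amine base limits migration of the double bond toward C2.

Step 7
Reactants: 15 1,4-bis[4-(benzyloxy)phenyl]-2-{(S)-[3,4-bis(benzyloxy)-2-methoxyphenyl](3,4-dimethoxyfuran-2-yl)methyl}-3-[(E)-3-(trimethylsilyl)prop-2-yn-1-ylidene]butane-1,4-dione (C2 epimer pair)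
Product: 16 1,4-bis[4-(benzyloxy)phenyl]-2-{(S)-[3,4-bis(benzyloxy)-2-methoxyphenyl](3,4-dimethoxyfuran-2-yl)methyl}-3-[(E)-prop-2-yn-1-ylidene]butane-1,4-dione (C2 epimer pair)
Conditions: n-Bu4NF (1.1 equiv), AcOH (1.5 equiv), THF, −20 → 0 °C
Reagents that add atoms: none
Why: Fluoride-induced protodesilylation of an alkynylsilane; acetic acid buffers the medium so that neither conjugate addition to the enynone nor isomerisation through the C2 enolate should occur.

Step 8
Reactants: 16 1,4-bis[4-(benzyloxy)phenyl]-2-{(S)-[3,4-bis(benzyloxy)-2-methoxyphenyl](3,4-dimethoxyfuran-2-yl)methyl}-3-[(E)-prop-2-yn-1-ylidene]butane-1,4-dione (C2 epimer pair)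
Product: 18 [4-(benzyloxy)phenyl]{(1S)-3-[4-(benzyloxy)benzoyl]-1-[3,4-bis(benzyloxy)-2-methoxyphenyl]-6-hydroxy-7,8-dimethoxy-1,2-dihydronaphthalen-2-yl}methanone (C2 epimer pair), via oxa-bridged cycloadduct 17 (not isolated)
Conditions: PhMe (0.01 M), BHT (10 mol %), 110 °C, sealed tube, Ar, dark
Reagents that add atoms: none
Why: Intramolecular normal-demand Diels–Alder reaction of the electron-rich 2-alkyl-3,4-dimethoxyfuran (C8a, C8, C7, C6 as diene) with the terminal alkyne C4a≡C5, the electron-poor far end of the C3 aroyl enynone; the addition is polarity-matched (free furan α-carbon C6 to the vinylogous acceptor carbon C5, then C4a to C8a), probably asynchronous, and needs no reagent. The 7-oxanorbornadiene 17 then opens by heterolysis of C8a–O, the charge being shared with C7 as a methyl oxocarbenium ion, and loss of the C6 proton (shuttled by the phenols present) gives aromatic ring A with a free C6 hydroxyl, so the step is an isomerisation pulled by aromatisation. The closest known reaction type is the intramolecular Diels–Alder reaction of furans with tethered alkynes followed by ring-opening aromatisation to phenols. The carbocycle (C1, C2, C3, C4, C4a, C8a) closes as the six-membered tether ring of the [4+2] addition through the new C4a–C8a bond, and the oxa-bridged six-membered ring (C4a, C5, C6, C7, C8, C8a) closes suprafacially through C4a–C8a and C5–C6. No lasting stereocentre is formed: the bridgeheads C6 and C8a become sp2, C1 is untouched and C2 stays an epimer pair. The selectivities needed are the site of addition and the direction of bridge opening: the four-atom tether and the (E) geometry let only the alkyne reach the furan, and because C6 is the only bridgehead with hydrogen only C8a–O cleavage can end in an arene, the other heterolysis being reversible. π-Acidic metal catalysts are avoided because they would move the oxygen to C5.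

Step 9
Reactants: 18 [4-(benzyloxy)phenyl]{(1S)-3-[4-(benzyloxy)benzoyl]-1-[3,4-bis(benzyloxy)-2-methoxyphenyl]-6-hydroxy-7,8-dimethoxy-1,2-dihydronaphthalen-2-yl}methanone (C2 epimer pair)
Product: 20 [4-(benzyloxy)phenyl]{(1S,2S)-3-[4-(benzyloxy)benzoyl]-1-[3,4-bis(benzyloxy)-2-methoxyphenyl]-6-hydroxy-7,8-dimethoxy-1,2-dihydronaphthalen-2-yl}methanone, via dilithium phenoxide dienolate 19 (not isolated)
Conditions: LiN(SiMe3)2 (2.3 equiv), THF, −78 → −40 °C; AcOH (6 equiv) in THF, −78 °C; Ar
Reagents that add atoms: none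
Why: Kinetic protonation of an enolate; the C1 aryl group is pseudoaxial (peri strain with the C8 methoxy group) and shields one face of planar C2, so the proton should enter trans to it and the aroyl group ends cis to the aryl group, which is C2 (S). Both epimers of 18 converge through the same dienolate, and α-protonation of a dienolate is kinetically preferred over γ-protonation at C4.

Step 10
Reactants: 20 [4-(benzyloxy)phenyl]{(1S,2S)-3-[4-(benzyloxy)benzoyl]-1-[3,4-bis(benzyloxy)-2-methoxyphenyl]-6-hydroxy-7,8-dimethoxy-1,2-dihydronaphthalen-2-yl}methanone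
Product: 23 [4-(benzyloxy)phenyl]{(1S,2S)-3-[4-(benzyloxy)benzoyl]-1-[3,4-bis(benzyloxy)-2-methoxyphenyl]-6,7-dihydroxy-8-methoxy-1,2-dihydronaphthalen-2-yl}methanone, via aryloxydichloroborane 21 (not isolated), via cyclic chloroborate 22 (not isolated)
Conditions: BCl3 (1.05 equiv), CH2Cl2, −78 °C; n-Bu4NI (1.1 equiv), −78 → 0 °C; ice-water
Reagents that add atoms: none
Why: Hydroxyl-directed cleavage of an aryl methyl ether; the only free phenol takes up the single equivalent of BCl3 on oxygen, boron then chelates the neighbouring C7 methoxy oxygen in a five-membered ring and iodide removes that methyl group (SN2) to give a cyclic borate that water hydrolyses. The C8 and C2' methyl ethers and the benzyl ethers have no boron to activate them, and no base is present to disturb C2.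

Step 11
Reactants: 23 [4-(benzyloxy)phenyl]{(1S,2S)-3-[4-(benzyloxy)benzoyl]-1-[3,4-bis(benzyloxy)-2-methoxyphenyl]-6,7-dihydroxy-8-methoxy-1,2-dihydronaphthalen-2-yl}methanone
Product: 24 (4-hydroxyphenyl)[(1S,2S)-1-(3,4-dihydroxy-2-methoxyphenyl)-6,7-dihydroxy-3-(4-hydroxybenzoyl)-8-methoxy-1,2-dihydronaphthalen-2-yl]methanone
Conditions: BCl3 (10 equiv), C6HMe5 (15 equiv), CH2Cl2, −78 °C; CHCl3–MeOH quench at −78 °C
Reagents that add atoms: none
Why: Lewis-acid debenzylation with a non-basic cation scavenger; BCl3 ionises the benzyl–oxygen bonds at −78 °C and pentamethylbenzene captures the benzyl cations before they can alkylate the electron-rich rings. Methyl ethers, the enone and the C1/C2 stereocentres should be untouched at this temperature, and no hydrogen is used, so C3=C4 stays.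

## Compound list

1 | 2,3,4-trihydroxybenzaldehyde | O=Cc1ccc(O)c(O)c1O | starting material
2 | 3,4-bis(benzyloxy)-2-hydroxybenzaldehyde | O=Cc1ccc(OCc2ccccc2)c(OCc2ccccc2)c1O | intermediate
3 | 3,4-bis(benzyloxy)-2-methoxybenzaldehyde | COc1c(C=O)ccc(OCc2ccccc2)c1OCc1ccccc1 | intermediate
4 | 1-[4-(benzyloxy)phenyl]ethan-1-one | CC(=O)c1ccc(OCc2ccccc2)cc1 | starting material
5 | (E)-1-[4-(benzyloxy)phenyl]-3-[3,4-bis(benzyloxy)-2-methoxyphenyl]prop-2-en-1-one | COc1c(/C=C/C(=O)c2ccc(OCc3ccccc3)cc2)ccc(OCc2ccccc2)c1OCc1ccccc1 | intermediate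
6 | 3,4-dimethoxyfuran | COc1cocc1OC | starting material
7 | (3S)-1-[4-(benzyloxy)phenyl]-3-[3,4-bis(benzyloxy)-2-methoxyphenyl]-3-(3,4-dimethoxyfuran-2-yl)propan-1-one | COc1c([C@H](CC(=O)c2ccc(OCc3ccccc3)cc2)c2occ(OC)c2OC)ccc(OCc2ccccc2)c1OCc1ccccc1 | intermediate
8 | 2-bromo-1-[4-(benzyloxy)phenyl]ethan-1-one | O=C(CBr)c1ccc(OCc2ccccc2)cc1 | starting material
9 | lithium (Z)-enolate of 7 (enolate carbon is C2) | [Li+].COc1c([C@H](/C=C(\[O-])c2ccc(OCc3ccccc3)cc2)c2occ(OC)c2OC)ccc(OCc2ccccc2)c1OCc1ccccc1 | intermediate (not isolated)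
10 | 1,4-bis[4-(benzyloxy)phenyl]-2-{(S)-[3,4-bis(benzyloxy)-2-methoxyphenyl](3,4-dimethoxyfuran-2-yl)methyl}butane-1,4-dione, C2 epimer pair | COc1c([C@H](C(CC(=O)c2ccc(OCc3ccccc3)cc2)C(=O)c2ccc(OCc3ccccc3)cc2)c2occ(OC)c2OC)ccc(OCc2ccccc2)c1OCc1ccccc1 | intermediate
11 | 3-(trimethylsilyl)prop-2-ynal | C[Si](C)(C)C#CC=O | starting material
12 | lithium (Z)-enolate of 10 at C3, C2 epimer pair | [Li+].COc1c([C@H](C(/C=C(\[O-])c2ccc(OCc3ccccc3)cc2)C(=O)c2ccc(OCc3ccccc3)cc2)c2occ(OC)c2OC)ccc(OCc2ccccc2)c1OCc1ccccc1 | intermediate (not isolated)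
13 | lithium aldolate: 10 carrying a 1-oxido-3-(trimethylsilyl)prop-2-yn-1-yl group on C3, diastereomer mixture | [Li+].COc1c([C@H](C(C(C([O-])C#C[Si](C)(C)C)C(=O)c2ccc(OCc3ccccc3)cc2)C(=O)c2ccc(OCc3ccccc3)cc2)c2occ(OC)c2OC)ccc(OCc2ccccc2)c1OCc1ccccc1 | intermediate (not isolated)
14 | methanesulfonate of the aldol, diastereomer mixture | COc1c([C@H](C(C(C(OS(C)(=O)=O)C#C[Si](C)(C)C)C(=O)c2ccc(OCc3ccccc3)cc2)C(=O)c2ccc(OCc3ccccc3)cc2)c2occ(OC)c2OC)ccc(OCc2ccccc2)c1OCc1ccccc1 | intermediate (not isolated)
15 | 1,4-bis[4-(benzyloxy)phenyl]-2-{(S)-[3,4-bis(benzyloxy)-2-methoxyphenyl](3,4-dimethoxyfuran-2-yl)methyl}-3-[(E)-3-(trimethylsilyl)prop-2-yn-1-ylidene]butane-1,4-dione, C2 epimer pair | COc1c([C@H](C(C(=O)c2ccc(OCc3ccccc3)cc2)/C(=C\C#C[Si](C)(C)C)C(=O)c2ccc(OCc3ccccc3)cc2)c2occ(OC)c2OC)ccc(OCc2ccccc2)c1OCc1ccccc1 | intermediate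
16 | 1,4-bis[4-(benzyloxy)phenyl]-2-{(S)-[3,4-bis(benzyloxy)-2-methoxyphenyl](3,4-dimethoxyfuran-2-yl)methyl}-3-[(E)-prop-2-yn-1-ylidene]butane-1,4-dione, C2 epimer pair | COc1c([C@H](C(C(=O)c2ccc(OCc3ccccc3)cc2)/C(=C\C#C)C(=O)c2ccc(OCc3ccccc3)cc2)c2occ(OC)c2OC)ccc(OCc2ccccc2)c1OCc1ccccc1 | intermediate
17 | oxa-bridged cycloadduct (7-oxanorbornadiene with oxygen between C6 and C8a, C7=C8 bis-methyl enol ether, C4a=C5 and C3=C4 alkenes; bridgeheads of either relative configuration, C2 epimer pair) | COc1c([C@H]2C34OC(C=C3C=C(C(=O)c3ccc(OCc5ccccc5)cc3)C2C(=O)c2ccc(OCc3ccccc3)cc2)C(OC)=C4OC)ccc(OCc2ccccc2)c1OCc1ccccc1 | intermediate (not isolated)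
18 | [4-(benzyloxy)phenyl]{(1S)-3-[4-(benzyloxy)benzoyl]-1-[3,4-bis(benzyloxy)-2-methoxyphenyl]-6-hydroxy-7,8-dimethoxy-1,2-dihydronaphthalen-2-yl}methanone, C2 epimer pair | COc1c([C@H]2c3c(cc(O)c(OC)c3OC)C=C(C(=O)c3ccc(OCc4ccccc4)cc3)C2C(=O)c2ccc(OCc3ccccc3)cc2)ccc(OCc2ccccc2)c1OCc1ccccc1 | intermediate
19 | dilithium salt of 18: C6 phenoxide and C2 dienolate | [Li+].[Li+].COc1c([C@H]2c3c(cc([O-])c(OC)c3OC)C=C(C(=O)c3ccc(OCc4ccccc4)cc3)C2=C([O-])c2ccc(OCc3ccccc3)cc2)ccc(OCc2ccccc2)c1OCc1ccccc1 | intermediate (not isolated)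
20 | [4-(benzyloxy)phenyl]{(1S,2S)-3-[4-(benzyloxy)benzoyl]-1-[3,4-bis(benzyloxy)-2-methoxyphenyl]-6-hydroxy-7,8-dimethoxy-1,2-dihydronaphthalen-2-yl}methanone | COc1c([C@H]2c3c(cc(O)c(OC)c3OC)C=C(C(=O)c3ccc(OCc4ccccc4)cc3)[C@H]2C(=O)c2ccc(OCc3ccccc3)cc2)ccc(OCc2ccccc2)c1OCc1ccccc1 | intermediate
21 | C6 aryloxydichloroborane of 20 | COc1c([C@H]2c3c(cc(OB(Cl)Cl)c(OC)c3OC)C=C(C(=O)c3ccc(OCc4ccccc4)cc3)[C@H]2C(=O)c2ccc(OCc3ccccc3)cc2)ccc(OCc2ccccc2)c1OCc1ccccc1 | intermediate (not isolated)
22 | cyclic chloroborate (2-chloro-1,3,2-dioxaborole across O6 and O7) | COc1c([C@H]2c3c(cc4OB(Cl)Oc4c3OC)C=C(C(=O)c3ccc(OCc4ccccc4)cc3)[C@H]2C(=O)c2ccc(OCc3ccccc3)cc2)ccc(OCc2ccccc2)c1OCc1ccccc1 | intermediate (not isolated)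
23 | [4-(benzyloxy)phenyl]{(1S,2S)-3-[4-(benzyloxy)benzoyl]-1-[3,4-bis(benzyloxy)-2-methoxyphenyl]-6,7-dihydroxy-8-methoxy-1,2-dihydronaphthalen-2-yl}methanone | COc1c([C@H]2c3c(cc(O)c(O)c3OC)C=C(C(=O)c3ccc(OCc4ccccc4)cc3)[C@H]2C(=O)c2ccc(OCc3ccccc3)cc2)ccc(OCc2ccccc2)c1OCc1ccccc1 | intermediate
24 | (4-hydroxyphenyl)[(1S,2S)-1-(3,4-dihydroxy-2-methoxyphenyl)-6,7-dihydroxy-3-(4-hydroxybenzoyl)-8-methoxy-1,2-dihydronaphthalen-2-yl]methanone | COc1c([C@H]2c3c(cc(O)c(O)c3OC)C=C(C(=O)c3ccc(O)cc3)[C@H]2C(=O)c2ccc(O)cc2)ccc(O)c1O | target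

## Step count and least certain steps

Total: 11 steps. Longest linear sequence: 11 steps, from 1 to 24; compounds 4, 6, 8 and 11 enter as purchased.

**Step 8 (key step).** The cycloaddition may be too slow, so that thermal decay of the terminal enynone (oligomerisation, or a 1,5-hydrogen shift from C2 to the alkyne terminus) overtakes it. Fallback: set out from 15 and heat the silyl alkyne itself, which cannot follow the terminal-alkyne decay paths, to give the C5-silylated phenol [4-(benzyloxy)phenyl]{(1S)-3-[4-(benzyloxy)benzoyl]-1-[3,4-bis(benzyloxy)-2-methoxyphenyl]-6-hydroxy-7,8-dimethoxy-5-(trimethylsilyl)-1,2-dihydronaphthalen-2-yl}methanone F1. Ipso-protodesilylation with CF3CO2H in CH2Cl2 at 0 °C (C5 is ortho to the hydroxyl and para to the C8 methoxy group) then returns to the route at 18; step 7 is skipped.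

**Step 4.** Face selectivity may be low because the chalcone holds Sc(OTf)3 through one oxygen only; a second alkylation of the furan is the other risk. Fallback: set out from 3 and condense it with 2-acetyl-1-methylimidazole to the two-point-binding acceptor (E)-3-[3,4-bis(benzyloxy)-2-methoxyphenyl]-1-(1-methylimidazol-2-yl)prop-2-en-1-one F2. Add 6 under Sc(OTf)3 with an indane-fused 2,6-bis(oxazolinyl)pyridine ligand to give (3S)-3-[3,4-bis(benzyloxy)-2-methoxyphenyl]-3-(3,4-dimethoxyfuran-2-yl)-1-(1-methylimidazol-2-yl)propan-1-one F3. Add 4-(benzyloxy)phenylmagnesium bromide to give the tertiary carbinol 1-[4-(benzyloxy)phenyl]-3-[3,4-bis(benzyloxy)-2-methoxyphenyl]-3-(3,4-dimethoxyfuran-2-yl)-1-(1-methylimidazol-2-yl)propan-1-ol F4. Methylate with MeOTf to the imidazolium triflate of F4, 2-{1-[4-(benzyloxy)phenyl]-3-[3,4-bis(benzyloxy)-2-methoxyphenyl]-3-(3,4-dimethoxyfuran-2-yl)-1-hydroxypropyl}-1,3-dimethylimidazolium trifluoromethanesulfonate F5, and treat it with DBU; loss of the imidazolium unit releases the ketone and returns to the route at 7.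

**Step 5.** Proton transfer from the acidic bromo ketone 8 to the enolate (followed by self-condensation of 8) and double alkylation may lower the conversion. Fallback: set out from 7, methylenate C2 with paraformaldehyde and diisopropylammonium trifluoroacetate in THF to the enone 1-[4-(benzyloxy)phenyl]-2-{[3,4-bis(benzyloxy)-2-methoxyphenyl](3,4-dimethoxyfuran-2-yl)methyl}prop-2-en-1-one F6. A Stetter addition of 4-(benzyloxy)benzaldehyde (thiazolium carbene catalyst, Et3N) then returns to the route at 10.

**Step 6.** The elimination may lose geometric control, or the base may move the double bond from C3=C4 toward C2. Fallback: set out from 10 and run step 6 without demanding selectivity. The (Z)-isomer, 1,4-bis[4-(benzyloxy)phenyl]-2-{(S)-[3,4-bis(benzyloxy)-2-methoxyphenyl](3,4-dimethoxyfuran-2-yl)methyl}-3-[(Z)-3-(trimethylsilyl)prop-2-yn-1-ylidene]butane-1,4-dione F7, is separated and equilibrated by reversible conjugate addition of catalytic DABCO in MeCN. Geometry is then under thermodynamic control, and the material returns to the route at 15.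

**Step 9.** Facial selectivity of the protonation may be poor, or protonation on oxygen may be followed by uncontrolled ketonisation. Fallback: set out from 16 and separate the C2 epimers by chromatography, recycling the unwanted one by brief equilibration with DBU. This gives the single epimer (2S)-1,4-bis[4-(benzyloxy)phenyl]-2-{(S)-[3,4-bis(benzyloxy)-2-methoxyphenyl](3,4-dimethoxyfuran-2-yl)methyl}-3-[(E)-prop-2-yn-1-ylidene]butane-1,4-dione F8. Cyclising it under the neutral conditions of step 8 involves no enolate, so the configuration is carried over and the route is rejoined at 20.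

**Step 10.** Site selectivity may be lost if a benzyl ether on the pendant ring is cleaved and the freed O3' then directs boron to the C2' methyl ether; the directed cleavage may also be slow. Fallback: set out from 20 and use oxidative instead of Lewis-acid demethylation. o-Iodoxybenzoic acid in DMF at rt should give the ortho-quinone [4-(benzyloxy)phenyl]{(1S,2S)-3-[4-(benzyloxy)benzoyl]-1-[3,4-bis(benzyloxy)-2-methoxyphenyl]-8-methoxy-6,7-dioxo-1,2,6,7-tetrahydronaphthalen-2-yl}methanone F9. Reduction in the same flask with aqueous Na2S2O4 returns to the route at 23.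

## Further compounds

F1 | step 8 | [4-(benzyloxy)phenyl]{(1S)-3-[4-(benzyloxy)benzoyl]-1-[3,4-bis(benzyloxy)-2-methoxyphenyl]-6-hydroxy-7,8-dimethoxy-5-(trimethylsilyl)-1,2-dihydronaphthalen-2-yl}methanone, C2 epimer pair | COc1c([C@H]2c3c(c([Si](C)(C)C)c(O)c(OC)c3OC)C=C(C(=O)c3ccc(OCc4ccccc4)cc3)C2C(=O)c2ccc(OCc3ccccc3)cc2)ccc(OCc2ccccc2)c1OCc1ccccc1
F2 | step 4 | (E)-3-[3,4-bis(benzyloxy)-2-methoxyphenyl]-1-(1-methylimidazol-2-yl)prop-2-en-1-one | COc1c(/C=C/C(=O)c2nccn2C)ccc(OCc2ccccc2)c1OCc1ccccc1
F3 | step 4 | (3S)-3-[3,4-bis(benzyloxy)-2-methoxyphenyl]-3-(3,4-dimethoxyfuran-2-yl)-1-(1-methylimidazol-2-yl)propan-1-one | COc1c([C@H](CC(=O)c2nccn2C)c2occ(OC)c2OC)ccc(OCc2ccccc2)c1OCc1ccccc1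
F4 | step 4 | 1-[4-(benzyloxy)phenyl]-3-[3,4-bis(benzyloxy)-2-methoxyphenyl]-3-(3,4-dimethoxyfuran-2-yl)-1-(1-methylimidazol-2-yl)propan-1-ol, C3 as in 7, carbinol epimers | COc1c([C@H](CC(O)(c2ccc(OCc3ccccc3)cc2)c2nccn2C)c2occ(OC)c2OC)ccc(OCc2ccccc2)c1OCc1ccccc1
F5 | step 4 | 2-{1-[4-(benzyloxy)phenyl]-3-[3,4-bis(benzyloxy)-2-methoxyphenyl]-3-(3,4-dimethoxyfuran-2-yl)-1-hydroxypropyl}-1,3-dimethylimidazolium trifluoromethanesulfonate | COc1c([C@H](CC(O)(c2ccc(OCc3ccccc3)cc2)c2n(C)cc[n+]2C)c2occ(OC)c2OC)ccc(OCc2ccccc2)c1OCc1ccccc1.[O-]S(=O)(=O)C(F)(F)F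
F6 | step 5 | 1-[4-(benzyloxy)phenyl]-2-{[3,4-bis(benzyloxy)-2-methoxyphenyl](3,4-dimethoxyfuran-2-yl)methyl}prop-2-en-1-one, methine carbon as in 7 | COc1c([C@H](C(=C)C(=O)c2ccc(OCc3ccccc3)cc2)c2occ(OC)c2OC)ccc(OCc2ccccc2)c1OCc1ccccc1
F7 | step 6 | 1,4-bis[4-(benzyloxy)phenyl]-2-{(S)-[3,4-bis(benzyloxy)-2-methoxyphenyl](3,4-dimethoxyfuran-2-yl)methyl}-3-[(Z)-3-(trimethylsilyl)prop-2-yn-1-ylidene]butane-1,4-dione, C2 epimer pair | COc1c([C@H](C(C(=O)c2ccc(OCc3ccccc3)cc2)/C(=C/C#C[Si](C)(C)C)C(=O)c2ccc(OCc3ccccc3)cc2)c2occ(OC)c2OC)ccc(OCc2ccccc2)c1OCc1ccccc1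
F8 | step 9 | (2S)-1,4-bis[4-(benzyloxy)phenyl]-2-{(S)-[3,4-bis(benzyloxy)-2-methoxyphenyl](3,4-dimethoxyfuran-2-yl)methyl}-3-[(E)-prop-2-yn-1-ylidene]butane-1,4-dione | COc1c([C@H]([C@H](C(=O)c2ccc(OCc3ccccc3)cc2)/C(=C\C#C)C(=O)c2ccc(OCc3ccccc3)cc2)c2occ(OC)c2OC)ccc(OCc2ccccc2)c1OCc1ccccc1
F9 | step 10 | [4-(benzyloxy)phenyl]{(1S,2S)-3-[4-(benzyloxy)benzoyl]-1-[3,4-bis(benzyloxy)-2-methoxyphenyl]-8-methoxy-6,7-dioxo-1,2,6,7-tetrahydronaphthalen-2-yl}methanone | COc1c([C@H]2C3=C(OC)C(=O)C(=O)C=C3C=C(C(=O)c3ccc(OCc4ccccc4)cc3)[C@H]2C(=O)c2ccc(OCc3ccccc3)cc2)ccc(OCc2ccccc2)c1OCc1ccccc1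
A1 | alternative 1 | 1-[4-(benzyloxy)phenyl]-3-[3,4-bis(benzyloxy)-2-methoxyphenyl]-3-{3,4-bis(benzyloxy)-2-methoxy-6-[3-(4-benzyloxyphenyl)prop-2-yn-1-yl]phenyl}propan-1-one, C1 as in the target | COc1c([C@H](CC(=O)c2ccc(OCc3ccccc3)cc2)c2c(CC#Cc3ccc(OCc4ccccc4)cc3)cc(OCc3ccccc3)c(OCc3ccccc3)c2OC)ccc(OCc2ccccc2)c1OCc1ccccc1
A2 | alternative 1 | 4-[3,4-bis(benzyloxy)-2-methoxyphenyl]-6,7-bis(benzyloxy)-1,3-bis[4-(benzyloxy)phenyl]-5-methoxy-4,9-dihydronaphtho[2,3-c]furan, C4 as C1 of the target | COc1c([C@H]2c3c(cc(OCc4ccccc4)c(OCc4ccccc4)c3OC)Cc3c2c(-c2ccc(OCc4ccccc4)cc2)oc3-c2ccc(OCc3ccccc3)cc2)ccc(OCc2ccccc2)c1OCc1ccccc1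
A3 | alternative 2 | 4,5-bis(benzyloxy)-2-[3,4-bis(benzyloxy)-2-methoxybenzyl]-3-methoxybenzaldehyde | COc1c(Cc2c(C=O)cc(OCc3ccccc3)c(OCc3ccccc3)c2OC)ccc(OCc2ccccc2)c1OCc1ccccc1
A4 | alternative 2 | (Z)-1,4-bis[4-(benzyloxy)phenyl]but-2-ene-1,4-dione | O=C(/C=C\C(=O)c1ccc(OCc2ccccc2)cc1)c1ccc(OCc2ccccc2)cc1
A5 | alternative 2 | all-cis 6,7-bis(benzyloxy)-2,3-bis[4-(benzyloxy)benzoyl]-1-[3,4-bis(benzyloxy)-2-methoxyphenyl]-8-methoxy-1,2,3,4-tetrahydronaphthalen-4-ol, C1 and C2 as in the target | COc1c([C@H]2c3c(cc(OCc4ccccc4)c(OCc4ccccc4)c3OC)[C@@H](O)[C@@H](C(=O)c3ccc(OCc4ccccc4)cc3)[C@H]2C(=O)c2ccc(OCc3ccccc3)cc2)ccc(OCc2ccccc2)c1OCc1ccccc1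
A6 | alternative 3 | (2E)-2-({4,5-bis(benzyloxy)-2-[(3-(benzyloxy)-4-hydroxy-2-methoxyphenyl)(hydroxy)methyl]-3-methoxyphenyl}methylidene)-1,4-bis[4-(benzyloxy)phenyl]butane-1,4-dione, racemic carbinol | COc1c(C(O)c2c(/C=C(\CC(=O)c3ccc(OCc4ccccc4)cc3)C(=O)c3ccc(OCc4ccccc4)cc3)cc(OCc3ccccc3)c(OCc3ccccc3)c2OC)ccc(O)c1OCc1ccccc1
A7 | alternative 3 | [4-(benzyloxy)phenyl]{(1S,2S)-6,7-bis(benzyloxy)-3-[4-(benzyloxy)benzoyl]-1-[3-(benzyloxy)-4-hydroxy-2-methoxyphenyl]-8-methoxy-1,2-dihydronaphthalen-2-yl}methanone | COc1c([C@H]2c3c(cc(OCc4ccccc4)c(OCc4ccccc4)c3OC)C=C(C(=O)c3ccc(OCc4ccccc4)cc3)[C@H]2C(=O)c2ccc(OCc3ccccc3)cc2)ccc(O)c1OCc1ccccc1
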